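**Strategy**

The synthesis rests on cutting the labdane down to ring A and reading the adjacent pair C10 (quaternary, carrying methyl C20 and C9) and C5 (carrying C6), whose ring B bonds are trans, as the β- and α-carbons of a cyclohexenone with C4 as carbonyl. In one copper-catalysed operation methyl is added to the ester-bearing β-carbon and the zinc enolate is allylated, which forms C10–C20 and C5–C6 and sets both stereocentres. The precursor is the achiral enone ester 1; its ester carbon becomes C9. Ring B is then closed by metathesis, C4 is completed by carbonylation and reductive methylation, and the C11–C16 chain from (S)-citronellol is joined at C9.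

Key step: step 1

Remark: locants C1–C20 below are the labdane locants of the target (ring A = C1–C5, C10; ring B = C5–C10).
Remark: the chiral sulfonate-bearing 4,5-diphenylimidazolinium salt that serves as carbene precursor for copper is not commercial; it is taken as made beforehand in a short sequence from 1,2-diphenylethylenediamine and used catalytically, in the enantiomeric form that gives the S configuration at the new quaternary carbon.
Remark: (S)-citronellol holds six chain carbons between its hydroxyl and its alkene, one more than C15–C11 needs, so its C6 is excised as CO2 (steps 11 and 12); the hydroxyl end becomes C15, which is what gives 13S.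

**Route**

Step 1
Reactants: 1 methyl 3-oxocyclohex-1-ene-1-carboxylate; 2 dimethylzinc; 3 allyl iodide
Product: 5 methyl (1S,2R)-1-methyl-3-oxo-2-(prop-2-en-1-yl)cyclohexane-1-carboxylate (allyl trans to ester), via methylzinc enolate 4 (not isolated)
Conditions: Cu(OTf)2 (2.5 mol %), chiral imidazolinium sulfonate (5 mol %), 2 (3 equiv), t-BuOMe, −30 °C; then 3 (5 equiv), DMPU, −30 °C → rt
Reagents that add atoms: none
Why: Me2Zn transmetalates to the carbene-bound copper, and the methylcopper species adds through a π-complex and reductive elimination to the enone β-carbon that carries the ester, giving quaternary C10 and the regiodefined methylzinc enolate 4, which allyl iodide then alkylates at C5 once DMPU is added. The closest known reaction type is the copper-catalysed asymmetric conjugate addition of dialkylzincs to β-ester cyclic enones combined with alkylation of the zinc enolate (three-component coupling). No ring is closed. C10 is set by the chiral carbene ligand on copper (catalyst control), and C5 by the substrate, because the electrophile should approach the enolate face anti to the pseudoaxial ester on the neighbouring quaternary carbon, which places allyl trans to the ester. The step needs methyl transfer to the ester-bearing carbon, secured by the ketone being the stronger acceptor, and C-allylation at hindered C5 without enolate equilibration, secured by the low basicity of the zinc enolate and the reactivity of the allylic iodide.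

Step 2
Reactants: 5 methyl (1S,2R)-1-methyl-3-oxo-2-(prop-2-en-1-yl)cyclohexane-1-carboxylate
Product: 7 methyl (1S,2R)-1-methyl-2-(prop-2-en-1-yl)-3-[(trifluoromethanesulfonyl)oxy]cyclohex-3-ene-1-carboxylate, via potassium enolate 6 (not isolated)
Conditions: KN(SiMe3)2, THF, −78 °C; then PhNTf2, −78 → 0 °C
Reagents that add atoms: N-phenylbis(trifluoromethanesulfonimide), O=S(=O)(N(c1ccccc1)S(=O)(=O)C(F)(F)F)C(F)(F)F
Why: Kinetic deprotonation and O-triflation (enol triflate formation) should occur at the open C3 methylene and not at the tertiary C5–H beside the quaternary carbon, which masks the ketone, prepares C4 for carbonylation and takes C5 out of reach of later bases.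

Step 3
Reactants: 7 methyl (1S,2R)-1-methyl-2-(prop-2-en-1-yl)-3-[(trifluoromethanesulfonyl)oxy]cyclohex-3-ene-1-carboxylate
Product: 8 (5S,6R)-5-(hydroxymethyl)-5-methyl-6-(prop-2-en-1-yl)cyclohex-1-en-1-yl trifluoromethanesulfonate
Conditions: i-Bu2AlH (2.5 equiv), CH2Cl2, −78 → 0 °C; Rochelle salt work-up
Reagents that add atoms: none
Why: Hydride reduction of the only ester gives the neopentyl alcohol, while the enol triflate and the terminal alkene are inert to i-Bu2AlH at low temperature.

Step 4
Reactants: 8 (5S,6R)-5-(hydroxymethyl)-5-methyl-6-(prop-2-en-1-yl)cyclohex-1-en-1-yl trifluoromethanesulfonate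
Product: 9 (5S,6R)-5-formyl-5-methyl-6-(prop-2-en-1-yl)cyclohex-1-en-1-yl trifluoromethanesulfonate
Conditions: Dess–Martin periodinane, CH2Cl2, rt
Reagents that add atoms: none
Why: Dess–Martin oxidation gives an aldehyde on a quaternary carbon, which can neither enolise nor epimerise.

Step 5
Reactants: 9 (5S,6R)-5-formyl-5-methyl-6-(prop-2-en-1-yl)cyclohex-1-en-1-yl trifluoromethanesulfonate
Product: 10 (5S,6R)-5-(1-hydroxyprop-2-en-1-yl)-5-methyl-6-(prop-2-en-1-yl)cyclohex-1-en-1-yl trifluoromethanesulfonate (both carbinol epimers)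
Conditions: CH2=CHMgBr, THF, −78 °C
Reagents that add atoms: vinylmagnesium bromide, C=C[Mg]Br
Why: Grignard 1,2-addition to the aldehyde brings in C8 as a vinyl group; the uncatalysed reagent leaves the enol triflate alone at −78 °C, and the new carbinol centre is erased in step 6.

Step 6
Reactants: 10 (5S,6R)-5-(1-hydroxyprop-2-en-1-yl)-5-methyl-6-(prop-2-en-1-yl)cyclohex-1-en-1-yl trifluoromethanesulfonate
Product: 11 (5S,6R)-5-methyl-5-(prop-2-enoyl)-6-(prop-2-en-1-yl)cyclohex-1-en-1-yl trifluoromethanesulfonate
Conditions: Dess–Martin periodinane, CH2Cl2, 0 °C → rt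
Reagents that add atoms: none
Why: Dess–Martin oxidation of the allylic alcohol gives the C9 vinyl ketone, which the adjacent quaternary carbon shields against polymerisation.

Step 7
Reactants: 11 (5S,6R)-5-methyl-5-(prop-2-enoyl)-6-(prop-2-en-1-yl)cyclohex-1-en-1-yl trifluoromethanesulfonate
Product: 12 (4aR,8aS)-8a-methyl-1-oxo-1,4,4a,7,8,8a-hexahydronaphthalen-5-yl trifluoromethanesulfonate (C9 ketone, C7=C8, C3=C4–OTf, H-5 α, C20 β)
Conditions: second-generation Grubbs catalyst (5 mol %), CH2Cl2 (0.01 M), 40 °C
Reagents that add atoms: none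
Why: Ring-closing metathesis between the allyl group and the vinyl ketone forms C7=C8 and ring B as a cyclohexenone with loss of ethylene, and the trans relationship of the two tethers set in step 1 becomes the trans ring fusion.

Step 8
Reactants: 12 (4aR,8aS)-8a-methyl-1-oxo-1,4,4a,7,8,8a-hexahydronaphthalen-5-yl trifluoromethanesulfonate
Product: 13 2-(trimethylsilyl)ethyl (4aS,8aR)-4a-methyl-5-oxo-3,4,4a,5,8,8a-hexahydronaphthalene-1-carboxylate
Conditions: Pd(OAc)2 (5 mol %), PPh3 (10 mol %), CO (1 atm), Me3SiCH2CH2OH (5 equiv), Et3N, DMF, 60 °C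
Reagents that add atoms: carbon monoxide, [C-]#[O+]; 2-(trimethylsilyl)ethanol, C[Si](C)(C)CCO
Why: Palladium-catalysed alkoxycarbonylation of the enol triflate (oxidative addition, CO insertion, alcoholysis) installs C19 as an ester that fluoride can later cleave despite the hindrance at C4.

Step 9
Reactants: 13 2-(trimethylsilyl)ethyl (4aS,8aR)-4a-methyl-5-oxo-3,4,4a,5,8,8a-hexahydronaphthalene-1-carboxylate
Product: 15 2-(trimethylsilyl)ethyl (4aS,8aR)-4a-methyl-5-[(trifluoromethanesulfonyl)oxy]-3,4,4a,7,8,8a-hexahydronaphthalene-1-carboxylate, via lithium enolate 14 (not isolated)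
Conditions: Li(s-Bu)3BH (1.05 equiv), THF, −78 °C; then N-(5-chloropyridin-2-yl)bis(trifluoromethanesulfonimide) (Comins' reagent), −78 → 0 °C
Reagents that add atoms: Comins' reagent, O=S(=O)(N(c1ccc(Cl)cn1)S(=O)(=O)C(F)(F)F)C(F)(F)F
Why: Conjugate hydride reduction of the β-unsubstituted cyclohexenone, favoured because quaternary C10 shields the carbonyl, gives the C8=C9 enolate regiospecifically and O-triflation traps it, while the less electrophilic trisubstituted enoate should not be reduced at −78 °C.

Step 10
Reactants: 16 (S)-citronellol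
Product: 17 {[(3S)-3,7-dimethyloct-6-en-1-yl]oxy}tri(propan-2-yl)silane
Conditions: i-Pr3SiCl, imidazole, DMF, rt
Reagents that add atoms: chlorotri(propan-2-yl)silane, CC(C)[Si](Cl)(C(C)C)C(C)C
Why: Silylation of the primary alcohol gives an alkyl silyl ether that withstands the later oxidative, radical, organozinc and dissolving-metal steps.

Step 11
Reactants: 17 {[(3S)-3,7-dimethyloct-6-en-1-yl]oxy}tri(propan-2-yl)silane
Product: 18 (4S)-4-methyl-6-{[tri(propan-2-yl)silyl]oxy}hexanoic acid
Conditions: RuCl3·xH2O (2 mol %), NaIO4 (4 equiv), EtOAc/MeCN/H2O, rt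
Reagents that add atoms: sodium periodate, [Na+].[O-]I(=O)(=O)=O; water, O
Why: Ruthenium-catalysed periodate cleavage (Sharpless conditions) of the trisubstituted alkene gives the carboxylic acid and acetone without touching the remote stereocentre.

Step 12
Reactants: 18 (4S)-4-methyl-6-{[tri(propan-2-yl)silyl]oxy}hexanoic acid
Product: 20 {[(3R)-5-iodo-3-methylpentyl]oxy}tri(propan-2-yl)silane, via acyl hypoiodite 19 (not isolated)
Conditions: PhI(OAc)2, I2, cyclohexane, hν (tungsten lamp), reflux
Reagents that add atoms: iodine, II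
Why: Suárez iododecarboxylation, in which the acyl hypoiodite fragments under light to CO2 and a primary radical that iodine captures, removes the one surplus carbon and leaves C11 as an iodide (the descriptor changes to R only because iodine outranks oxygen).

Step 13
Reactants: 15 2-(trimethylsilyl)ethyl (4aS,8aR)-4a-methyl-5-[(trifluoromethanesulfonyl)oxy]-3,4,4a,7,8,8a-hexahydronaphthalene-1-carboxylate; 20 {[(3R)-5-iodo-3-methylpentyl]oxy}tri(propan-2-yl)silane
Product: 22 2-(trimethylsilyl)ethyl (13S)-15-{[tri(propan-2-yl)silyl]oxy}-17,18-dinorlabda-3,8-dien-19-oate (H-5 α, C20 β), via alkylzinc iodide 21 (not isolated)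
Conditions: 20, Zn dust, LiCl, THF, 40 °C; then 15, Pd(PPh3)4 (5 mol %), THF/NMP, 60 °C
Reagents that add atoms: none
Why: Negishi coupling, in which zinc insertion into the primary iodide gives an alkylzinc that transmetalates to the vinylpalladium formed from the C9 triflate, forms C9–C11 with the double bond fixed at C8=C9 and tolerates the ester and the silyl ether.

Step 14
Reactants: 22 2-(trimethylsilyl)ethyl (13S)-15-{[tri(propan-2-yl)silyl]oxy}-17,18-dinorlabda-3,8-dien-19-oate
Product: 24 2-(trimethylsilyl)ethyl (13S)-15-{[tri(propan-2-yl)silyl]oxy}-17-norlabd-8-en-19-oate (C18 methyl α, C19 ester β), via lithium ester enolate 23 (not isolated)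
Conditions: Li (2.5 equiv), NH3(l)/THF, t-BuOH (1 equiv), −78 °C; then MeI, −78 → −33 °C
Reagents that add atoms: iodomethane, CI
Why: Dissolving-metal reduction of the unsaturated ester gives the C4 ester enolate (reductive alkylation), which MeI should attack from the α face, away from the axial C10 methyl, so that C18 becomes equatorial and the C19 ester axial, while the isolated trisubstituted alkene and the alkyl silyl ether are inert.

Step 15
Reactants: 24 2-(trimethylsilyl)ethyl (13S)-15-{[tri(propan-2-yl)silyl]oxy}-17-norlabd-8-en-19-oate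
Product: 26 2-(trimethylsilyl)ethyl (8R,13S)-8-hydroxy-15-{[tri(propan-2-yl)silyl]oxy}-17-norlabdan-19-oate (8α-OH, H-9 α), via alkylborane 25 (not isolated)
Conditions: BH3·THF, THF, 0 °C → rt; then NaOH, H2O2, 0 °C → rt
Reagents that add atoms: hydrogen peroxide, OO
Why: Hydroboration–oxidation should place boron on the less substituted C8 and hydrogen on C9, both from the α face opposite the axial C10 methyl, so that the C9 side chain is β and equatorial and oxidation with retention gives the 8α alcohol.

Step 16
Reactants: 26 2-(trimethylsilyl)ethyl (8R,13S)-8-hydroxy-15-{[tri(propan-2-yl)silyl]oxy}-17-norlabdan-19-oate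
Product: 27 2-(trimethylsilyl)ethyl (13S)-8-oxo-15-{[tri(propan-2-yl)silyl]oxy}-17-norlabdan-19-oate
Conditions: Dess–Martin periodinane, CH2Cl2, rt
Reagents that add atoms: none
Why: Dess–Martin oxidation gives the C8 ketone under neutral conditions, and C9 already carries its side chain in the more stable equatorial position.

Step 17
Reactants: 27 2-(trimethylsilyl)ethyl (13S)-8-oxo-15-{[tri(propan-2-yl)silyl]oxy}-17-norlabdan-19-oate
Product: 28 2-(trimethylsilyl)ethyl (13S)-15-{[tri(propan-2-yl)silyl]oxy}labd-8(17)-en-19-oate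
Conditions: Ph3PCH3Br (3 equiv), KOt-Bu (2.8 equiv), toluene, rt → 80 °C
Reagents that add atoms: methyltriphenylphosphonium bromide, C[P+](c1ccccc1)(c1ccccc1)c1ccccc1.[Br-]
Why: Wittig methylenation installs C17; any enolisation toward C9 returns the thermodynamically preferred equatorial side chain, and the hindered ester does not react with the ylide.

Step 18
Reactants: 28 2-(trimethylsilyl)ethyl (13S)-15-{[tri(propan-2-yl)silyl]oxy}labd-8(17)-en-19-oate
Product: 29 (13S)-15-hydroxylabd-8(17)-en-19-oic acid
Conditions: Bu4NF (5 equiv), THF/DMF, rt → 50 °C; then dilute HCl to pH 3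
Reagents that add atoms: none
Why: Fluoride-induced desilylation removes the silyl ether and cleaves the 2-(trimethylsilyl)ethyl ester by attack at silicon and loss of ethylene, a fragmentation that does not need access to the hindered C19 carbonyl.

Step 19
Reactants: 29 (13S)-15-hydroxylabd-8(17)-en-19-oic acid
Product: 30 (13S)-15-(octadecanoyloxy)labd-8(17)-en-19-oic acid (CNP0298278.1)
Conditions: CH3(CH2)16COCl (1.3 equiv), pyridine, DMAP (cat.), CH2Cl2, 0 °C → rt; then aq NaHCO3/THF, acidify
Reagents that add atoms: stearoyl chloride, CCCCCCCCCCCCCCCCCC(=O)Cl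
Why: DMAP-catalysed acylation esterifies the primary C15 alcohol, while the tertiary axial acid cannot be esterified and any mixed anhydride formed at it is hydrolysed at its unhindered stearoyl carbonyl during the bicarbonate work-up.

**Compound list**

1 | methyl 3-oxocyclohex-1-ene-1-carboxylate | COC(=O)C1=CC(=O)CCC1 | starting material
2 | dimethylzinc | C[Zn]C | starting material
3 | allyl iodide (3-iodoprop-1-ene) | C=CCI | starting material
4 | methylzinc (S)-3-(methoxycarbonyl)-3-methylcyclohex-1-en-1-olate (not isolated) | COC(=O)[C@@]1(C)CCCC(O[Zn]C)=C1 | intermediate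
5 | methyl (1S,2R)-1-methyl-3-oxo-2-(prop-2-en-1-yl)cyclohexane-1-carboxylate | COC(=O)[C@@]1(C)CCCC(=O)[C@@H]1CC=C | intermediate
6 | potassium enolate of 5 toward C3 (not isolated) | COC(=O)[C@@]1(C)CCC=C(O[K])[C@@H]1CC=C | intermediate
7 | methyl (1S,2R)-1-methyl-2-(prop-2-en-1-yl)-3-[(trifluoromethanesulfonyl)oxy]cyclohex-3-ene-1-carboxylate | COC(=O)[C@@]1(C)CCC=C(OS(=O)(=O)C(F)(F)F)[C@@H]1CC=C | intermediate
8 | (5S,6R)-5-(hydroxymethyl)-5-methyl-6-(prop-2-en-1-yl)cyclohex-1-en-1-yl trifluoromethanesulfonate | OC[C@@]1(C)CCC=C(OS(=O)(=O)C(F)(F)F)[C@@H]1CC=C | intermediate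
9 | (5S,6R)-5-formyl-5-methyl-6-(prop-2-en-1-yl)cyclohex-1-en-1-yl trifluoromethanesulfonate | O=C[C@@]1(C)CCC=C(OS(=O)(=O)C(F)(F)F)[C@@H]1CC=C | intermediate
10 | (5S,6R)-5-(1-hydroxyprop-2-en-1-yl)-5-methyl-6-(prop-2-en-1-yl)cyclohex-1-en-1-yl trifluoromethanesulfonate, both carbinol epimers | C=CC(O)[C@@]1(C)CCC=C(OS(=O)(=O)C(F)(F)F)[C@@H]1CC=C | intermediate
11 | (5S,6R)-5-methyl-5-(prop-2-enoyl)-6-(prop-2-en-1-yl)cyclohex-1-en-1-yl trifluoromethanesulfonate | C=CC(=O)[C@@]1(C)CCC=C(OS(=O)(=O)C(F)(F)F)[C@@H]1CC=C | intermediate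
12 | (4aR,8aS)-8a-methyl-1-oxo-1,4,4a,7,8,8a-hexahydronaphthalen-5-yl trifluoromethanesulfonate | O=C1C=CC[C@@H]2[C@]1(C)CCC=C2OS(=O)(=O)C(F)(F)F | intermediate
13 | 2-(trimethylsilyl)ethyl (4aS,8aR)-4a-methyl-5-oxo-3,4,4a,5,8,8a-hexahydronaphthalene-1-carboxylate | O=C1C=CC[C@@H]2[C@]1(C)CCC=C2C(=O)OCC[Si](C)(C)C | intermediate
14 | lithium C8=C9 enolate from conjugate reduction of 13 (not isolated) | [Li]OC1=CCC[C@@H]2[C@]1(C)CCC=C2C(=O)OCC[Si](C)(C)C | intermediate
15 | 2-(trimethylsilyl)ethyl (4aS,8aR)-4a-methyl-5-[(trifluoromethanesulfonyl)oxy]-3,4,4a,7,8,8a-hexahydronaphthalene-1-carboxylate | O=S(=O)(OC1=CCC[C@@H]2[C@]1(C)CCC=C2C(=O)OCC[Si](C)(C)C)C(F)(F)F | intermediate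
16 | (S)-citronellol, (3S)-3,7-dimethyloct-6-en-1-ol | CC(C)=CCC[C@H](C)CCO | starting material
17 | {[(3S)-3,7-dimethyloct-6-en-1-yl]oxy}tri(propan-2-yl)silane | CC(C)=CCC[C@H](C)CCO[Si](C(C)C)(C(C)C)C(C)C | intermediate
18 | (4S)-4-methyl-6-{[tri(propan-2-yl)silyl]oxy}hexanoic acid | OC(=O)CC[C@H](C)CCO[Si](C(C)C)(C(C)C)C(C)C | intermediate
19 | acyl hypoiodite of 18 (not isolated) | IOC(=O)CC[C@H](C)CCO[Si](C(C)C)(C(C)C)C(C)C | intermediate
20 | {[(3R)-5-iodo-3-methylpentyl]oxy}tri(propan-2-yl)silane | ICC[C@H](C)CCO[Si](C(C)C)(C(C)C)C(C)C | intermediate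
21 | {(3R)-3-methyl-5-{[tri(propan-2-yl)silyl]oxy}pentyl}zinc iodide (not isolated) | I[Zn]CC[C@H](C)CCO[Si](C(C)C)(C(C)C)C(C)C | intermediate
22 | 2-(trimethylsilyl)ethyl (13S)-15-{[tri(propan-2-yl)silyl]oxy}-17,18-dinorlabda-3,8-dien-19-oate | C1(CC[C@H](C)CCO[Si](C(C)C)(C(C)C)C(C)C)=CCC[C@@H]2[C@]1(C)CCC=C2C(=O)OCC[Si](C)(C)C | intermediate
23 | lithium C4 ester enolate from reduction of 22 (not isolated) | C1(CC[C@H](C)CCO[Si](C(C)C)(C(C)C)C(C)C)=CCC[C@@H]2[C@]1(C)CCCC2=C(O[Li])OCC[Si](C)(C)C | intermediate
24 | 2-(trimethylsilyl)ethyl (13S)-15-{[tri(propan-2-yl)silyl]oxy}-17-norlabd-8-en-19-oate | C1(CC[C@H](C)CCO[Si](C(C)C)(C(C)C)C(C)C)=CCC[C@@H]2[C@]1(C)CCC[C@]2(C)C(=O)OCC[Si](C)(C)C | intermediate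
25 | 8α-boranyl adduct of 24 (not isolated) | B[C@@H]1CC[C@@H]2[C@](C)(CCC[C@]2(C)C(=O)OCC[Si](C)(C)C)[C@H]1CC[C@H](C)CCO[Si](C(C)C)(C(C)C)C(C)C | intermediate
26 | 2-(trimethylsilyl)ethyl (8R,13S)-8-hydroxy-15-{[tri(propan-2-yl)silyl]oxy}-17-norlabdan-19-oate | O[C@@H]1CC[C@@H]2[C@](C)(CCC[C@]2(C)C(=O)OCC[Si](C)(C)C)[C@H]1CC[C@H](C)CCO[Si](C(C)C)(C(C)C)C(C)C | intermediate
27 | 2-(trimethylsilyl)ethyl (13S)-8-oxo-15-{[tri(propan-2-yl)silyl]oxy}-17-norlabdan-19-oate | O=C1CC[C@@H]2[C@](C)(CCC[C@]2(C)C(=O)OCC[Si](C)(C)C)[C@H]1CC[C@H](C)CCO[Si](C(C)C)(C(C)C)C(C)C | intermediate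
28 | 2-(trimethylsilyl)ethyl (13S)-15-{[tri(propan-2-yl)silyl]oxy}labd-8(17)-en-19-oate | C=C1CC[C@@H]2[C@](C)(CCC[C@]2(C)C(=O)OCC[Si](C)(C)C)[C@H]1CC[C@H](C)CCO[Si](C(C)C)(C(C)C)C(C)C | intermediate
29 | (13S)-15-hydroxylabd-8(17)-en-19-oic acid | C=C1CC[C@@H]2[C@](C)(CCC[C@]2(C)C(=O)O)[C@H]1CC[C@H](C)CCO | intermediate
30 | (13S)-15-(octadecanoyloxy)labd-8(17)-en-19-oic acid, i.e. (1S,4aR,5S,8aR)-1,4a-dimethyl-6-methylidene-5-[(3S)-3-methyl-5-(octadecanoyloxy)pentyl]decahydronaphthalene-1-carboxylic acid | C=C1CC[C@@H]2[C@](C)(CCC[C@]2(C)C(=O)O)[C@H]1CC[C@H](C)CCOC(=O)CCCCCCCCCCCCCCCCC | target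

**Count and risks**

Total steps: 19. Longest linear sequence: 16 steps (steps 1–9 and 13–19, from 1 to 30); the side chain takes 3 steps (10–12) before it joins.

Steps most likely to fail:

Step 1. The zinc enolate may be allylated only slowly next to the quaternary carbon, so that proton exchange, O-allylation or attack on the wrong face erodes regio- and diastereocontrol at C5. Fallback: setting out from 1, the conjugate methylation is run as before, but enolate 4 is captured on oxygen with allyl chloroformate to give the allyl enol carbonate F1, which is purified. Pd(PPh3)4 in THF at room temperature then triggers decarboxylative allylation (Tsuji reaction): the palladium enolate is allylated regiospecifically at C5, again anti to the axial ester, and the sequence comes back to the route at 5.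

Step 14. Under dissolving-metal conditions the ester may be over-reduced, or the enolate may be protonated before it is methylated, and face selectivity at C4 may be incomplete. Fallback: setting out from 22, the enoate is reduced conjugatively with SmI2 in THF/N,N-dimethylacetamide with t-BuOH to the saturated ester F2 (either C4 epimer serves). LiN(i-Pr)2 in THF at −78 °C then regenerates enolate 23 under aprotic conditions, MeI alkylates it from the α face, and the sequence comes back to the route at 24.

Step 13. Oxidative addition and transmetalation at the triflate flanked by quaternary C10 may be slow, so that the alkylzinc is consumed by protonation or β-hydride elimination and the triflate is merely reduced. Fallback: setting out from 20, iodine–lithium exchange with t-BuLi (2 equiv, Et2O, −78 °C) gives the alkyllithium F3, which B-methoxy-9-borabicyclo[3.3.1]nonane captures as the lithium borinate F4. This borate couples with 15 under Pd(OAc)2, SPhos and aqueous K3PO4 in THF/DMF (B-alkyl Suzuki–Miyaura coupling) and the sequence comes back to the route at 22.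

Further compounds

F1 | step 1 | methyl (S)-1-methyl-3-{[(prop-2-en-1-yloxy)carbonyl]oxy}cyclohex-2-ene-1-carboxylate | COC(=O)[C@@]1(C)CCCC(OC(=O)OCC=C)=C1
F2 | step 14 | 2-(trimethylsilyl)ethyl (13S)-15-{[tri(propan-2-yl)silyl]oxy}-17,18-dinorlabd-8-en-19-oate, C4 epimers | C1(CC[C@H](C)CCO[Si](C(C)C)(C(C)C)C(C)C)=CCC[C@@H]2[C@]1(C)CCCC2C(=O)OCC[Si](C)(C)C
F3 | step 13 | {(3S)-3-methyl-5-{[tri(propan-2-yl)silyl]oxy}pentyl}lithium | [Li]CC[C@H](C)CCO[Si](C(C)C)(C(C)C)C(C)C
F4 | step 13 | lithium 9-methoxy-9-{(3S)-3-methyl-5-{[tri(propan-2-yl)silyl]oxy}pentyl}-9-boranuidabicyclo[3.3.1]nonane | [Li+].CO[B-]1(CC[C@H](C)CCO[Si](C(C)C)(C(C)C)C(C)C)C2CCCC1CCC2
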